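## Analysis of the target

Germacranolide numbering is used throughout: ring C1 to C10, lactone oxygen on C6, C7 bearing C11 (C12 carbonyl, C13 methylene), C14 on C10, C15 on C4.

- **Ring system.** Target 39 is a cyclodeca-1(10),4-diene with a trans-fused α-methylene-γ-lactone across C6–C7. Both trisubstituted alkenes are ring-cis: C1=C10 is Z and carries the C14 hydroxymethyl on its fully substituted carbon; C4=C5 is E by the sequence rule but has C3 and C6 on the same side, and carries C15.
- **Stereocentres.** Four contiguous centres run from C6 to C9 (6R,7S,8R,9S). O8 carries an (S)-2-methylbutanoate and O9 an acetate. The C8/C9 oxygens are erythro, so they map onto C3/C2 of D-erythrose with C10 at the aldehyde end.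
- **Sensitive groups.** The exo-methylene lactone is a Michael acceptor. Two different esters sit on vicinal oxygens (acyl migration), next to a lactone that could move from O6 to O8. There are two primary allylic alcohols, and the 1,5-diene in a medium ring could undergo Cope rearrangement on strong heating.
- **What is hard.** A ten-membered carbocycle is the worst size for direct closure. Two oxygenated trisubstituted alkenes need defined geometry, and four hydroxyls must be differentiated.
- **Feature the plan rests on.** The C6 oxygen and C10 are 1,3-related through C1, and C10 is the fully substituted alkene carbon bearing CH2OH. This is what remains when a C6 alkoxide breaks a C1–C6 bond while a C10 spiro-epoxide opens. C1–C6 is then the fusion bond of a cis-decalin (ring A: C1 to C6; ring B: C6, C1, C10, C9, C8, C7).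

## Retrosynthetic reasoning

**39 back to 36.** The two primary allylic alcohols are masked as robust silyl ethers (38), and the two esters are put on one after the other (37, then 38) from diol 36. The ester groups are base-sensitive and prone to migrate, so they come last; the silyl ethers are chosen to survive the acid that frees the diol from acetonide 35.

**35 back to 29.** The lactone C12–O6 bond is cut to diol 32, so that the lactone arises by selective oxidation of the primary allylic alcohol and trapping by the C6 hydroxyl. The C6 carbinol comes from ketone 30 by 1,2-reduction (31), and 30 is the silyl ether of 29. The ketone at C6 is what the fragmentation leaves behind.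

**29 back to 27 (key disconnection).** The ten-membered ring is not cut open but re-bonded: a C1–C6 bond is drawn, C10 becomes a spiro-epoxide and C6 a tertiary carbinol. Cleaving here, rather than at a ring bond, means the medium ring is released from two six-membered rings and never closed directly. Both alkene geometries follow from ring constraints (C4=C5 from the cyclohexene, C1=C10 from the antiperiplanar arrangement in ring B). The forward reaction must break C1–C6 with the epoxide oxygen antiperiplanar, and must not epimerise C7.

**27 back to 23.** The epoxide is a methylene-transfer product of ketone 25. The ketone comes from secondary alcohol 24, freed from silyl ether 23. The C10 oxygen is carried at the alcohol level until ring B exists, because a C6/C10 dicarbonyl would be a 1,3-diketone.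

**23 back to 21.** Ring B is cut at C6–C7, an intramolecular Barbier allylation of the ring A enone carbonyl by allylic bromide 21. This bond is chosen because it sets the tertiary carbinol and C7 together and brings in the C11 exo-methylene directly. The four existing centres on C1, C10, C9 and C8 should dictate the chair of the forming ring.

**21 back to 14 and 17.** The 2-substituted allyl unit comes from vinyl bromide 17 (made from 15 and 16), added to aldehyde 14 to give 19, followed by allylic transposition to the bromide. Aldehyde 14 comes from the primary silyl ether in 13.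

**13 back to 6 and 10.** The C1–C10 bond is an anti, Felkin-selective aldol between the kinetic enolate of enone 6 and aldehyde 10 (12, then silylated). This one step sets C1 relative to the sugar-derived C9, so the chiral pool controls everything else.

**6 and 10 back to starting materials.** Enone 6 is the silyl ether of 5, from vinylogous ester 1 and stannane 2 by Stork–Danheiser transposition. Aldehyde 10 comes from lactone 7 through Weinreb amide 8 and its silyl ether 9, so the lactone carbonyl becomes C10 and the CH2O end becomes C7.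

## Alternatives that were turned down

**Alternative 1: closure at C9–C10 by alkenylchromium addition.**
- Disconnection and key step: the ring is opened between C9 and C10. Seco compound A2 carries a C10 alkenyl iodide and a C9 aldehyde; a divalent-chromium, nickel-catalysed coupling would give macrocycle A1, forming C9–C10, the C9 carbinol and the ring at once.
- For: it is late and convergent, the conditions tolerate lactone, ester and silyl ethers, and the alkene geometry is fixed in the iodide. The C8 ester is already in place, so O8 and O9 never have to be told apart. On that point it is stronger than the chosen route.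
- Against: it is a direct closure of a ten-membered carbocycle containing two cis alkenes, with full entropic and transannular cost. The C9 configuration would be decided by a macrocyclic transition state with no controlling element. The α-acyloxy aldehyde in A2 is prone to C8 epimerisation, acyl migration and elimination. A2 itself needs the C6–C8 triad and two trisubstituted alkenes built in open-chain form.
- Comparison: the chosen route pays no cyclisation entropy and takes C8/C9 from the chiral pool. In exchange it must discriminate a diol late and reduce a ketone.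

**Alternative 2: closure at C5–C6 by vinylsilane capture of a lactone oxocarbenium ion.**
- Disconnection and key step: a boron Lewis acid would ionise the C6 methoxy group of γ-methoxy lactone A4, and the tethered (E)-vinylsilane would attack through C5 with loss of silicon to give A3.
- For: attack on a five-membered cation anti to the C7 substituent sets C6 trans to C7. This is more reliable than a ketone reduction on a medium ring, so on the C6 configuration it is stronger than the chosen route. Alkene geometry is transferred from the silane.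
- Against: it is again a direct ten-membered closure, now through a short-lived cation. Elimination to a butenolide, intermolecular capture, and ionisation of the allylic C9 oxygen or the acetonide all compete. A3 lacks C13, so a late, base-mediated α-methylenation of two or three steps is still required on a sensitive compound.
- Comparison: the chosen route carries the exo-methylene from step 10 and avoids medium-ring cyclisation. For C6 it offers a reduction with an inversion backstop.

**Alternative 3: ring contraction by enolate [2,3]-Wittig rearrangement.**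
- Disconnection and key step: C7–C8 is cut and the ring enlarged to thirteen-membered keto ether A6. A lithium amide would form the C8 enolate, which rearranges through C8, its oxygen, C13, C11 and C7 to give ten-membered ketol A5.
- For: like the chosen route it avoids direct medium-ring closure. It delivers the C11 methylene unit and two stereocentres in one step. It leaves O8 as a free hydroxyl and C9 as a ketone, a built-in differentiation that is stronger than the late diol discrimination of the chosen route.
- Against: enolate Wittig shifts of α-alkoxy ketones compete with [1,2] shift and aldol pathways. C7 and C8 would be set through a flexible thirteen-membered transition state relative to C6. The C9 ketone then needs another unguided reduction, and the C6 silyl ether must be told apart from two primary ones. None of C6 to C9 comes from the chiral pool.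
- Comparison: the chosen route has C8 and C9 beyond doubt and fixes C1, C6 and C7 by a chair analysis. It is weaker only in how O8 and O9 are differentiated.

Key step: step 16

Remark: 19 is carried as a mixture of C7 epimers and 21 as an E/Z mixture, because both elements vanish in allylindium 22; their SMILES leave these elements open.
Remark: the acyl group on O8 is (S)-2-methylbutanoyl, as the target SMILES requires.

## Route

Step 1
Reactants: 1 3-ethoxycyclohex-2-en-1-one; 2 tributyl[(methoxymethoxy)methyl]stannane
Product: 5 3-(hydroxymethyl)cyclohex-2-en-1-one, via carbinol adduct 3 (not isolated), via MOM enone 4 (not isolated)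
Conditions: 2, n-BuLi, THF, −78 °C; then 1, −78 °C; then 3 M HCl, THF, rt; then conc. HCl, MeOH, 50 °C
Reagents that add atoms: water, O
Why: Tin–lithium exchange gives (methoxymethoxy)methyllithium, which adds 1,2 to the vinylogous ester (Stork–Danheiser sequence); aqueous acid transposes the carbonyl, and stronger acid in methanol removes the MOM acetal.

Step 2
Reactants: 5 3-(hydroxymethyl)cyclohex-2-en-1-one
Product: 6 3-{[tert-butyl(diphenyl)silyl]oxymethyl}cyclohex-2-en-1-one
Conditions: TBDPSCl, imidazole, CH2Cl2, 0 °C to rt
Reagents that add atoms: tert-butyl(chloro)diphenylsilane, CC(C)(C)[Si](Cl)(c1ccccc1)c1ccccc1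
Why: Standard silylation of a primary allylic alcohol; the TBDPS ether is chosen because it must survive enolate, alkoxide and aqueous acid later.

Step 3
Reactants: 7 2,3-O-isopropylidene-D-erythronolactone
Product: 8 (4R,5R)-5-(hydroxymethyl)-N-methoxy-N,2,2-trimethyl-1,3-dioxolane-4-carboxamide
Conditions: MeNH(OMe)·HCl, AlMe3, CH2Cl2, 0 °C to rt
Reagents that add atoms: N,O-dimethylhydroxylamine hydrochloride, CNOC.Cl
Why: Aluminium amide aminolysis of the lactone (Weinreb amide formation) frees the C7 hydroxyl and leaves C10 as a latent aldehyde; both stereocentres are untouched. The γ-hydroxy amide relactonises on standing and is silylated at once.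

Step 4
Reactants: 8 hydroxy Weinreb amide
Product: 9 (4R,5R)-N-methoxy-N,2,2-trimethyl-5-[(triethylsilyl)oxymethyl]-1,3-dioxolane-4-carboxamide
Conditions: TESCl, imidazole, CH2Cl2, 0 °C
Reagents that add atoms: chlorotriethylsilane, CC[Si](Cl)(CC)CC
Why: Silylation of the primary alcohol blocks relactonisation; a triethylsilyl ether is chosen because it can later be oxidised directly.

Step 5
Reactants: 9 silylated Weinreb amide
Product: 10 2,3-O-isopropylidene-4-O-triethylsilyl-D-erythrose
Conditions: iBu2AlH, THF, −78 °C; Rochelle salt
Reagents that add atoms: none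
Why: Weinreb amide reduction stops at the aldehyde through the stable chelated tetrahedral intermediate; at −78 °C the cis-dioxolane α-centre does not epimerise.

Step 6
Reactants: 6 silyloxymethyl enone; 10 erythrose aldehyde
Product: 12 Felkin-type aldol adduct (1,10-anti and 9,10-anti), via lithium dienolate 11 (not isolated)
Conditions: LiN(iPr)2, THF, −78 °C; then 10, −78 °C, 15 min; AcOH, −78 °C
Reagents that add atoms: none
Why: Kinetic α′-deprotonation gives the cross-conjugated (E)-enolate, which reacts through a Zimmerman–Traxler chair to the anti aldol. Felkin–Anh attack anti to the α-oxygen of the dioxolane aldehyde sets C10 anti to O9, so C2 on C1 and O9 end up syn along the chain, which is the C1 configuration the decalin needs.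

Step 7
Reactants: 12 aldol adduct
Product: 13 bis(triethylsilyl) ether
Conditions: TESOTf, 2,6-lutidine, CH2Cl2, −78 °C
Reagents that add atoms: triethylsilyl trifluoromethanesulfonate, CC[Si](CC)(CC)OS(=O)(=O)C(F)(F)F
Why: Silylation of the β-hydroxy ketone stops retro-aldol and dehydration and later keeps the C10 oxygen equatorial in the cyclisation.

Step 8
Reactants: 13 bis(triethylsilyl) ether
Product: 14 C7 aldehyde
Conditions: (COCl)2, DMSO, CH2Cl2, −78 to −40 °C; then Et3N, −78 to 0 °C
Reagents that add atoms: none
Why: Under Swern conditions a primary triethylsilyl ether is cleaved and oxidised directly to the aldehyde, while the hindered secondary triethylsilyl ether and the TBDPS ether survive; this saves a separate deprotection.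

Step 9
Reactants: 15 4-methoxybenzyl alcohol; 16 2,3-dibromoprop-1-ene
Product: 17 1-{[(2-bromoprop-2-en-1-yl)oxy]methyl}-4-methoxybenzene
Conditions: NaH, THF, 0 °C to rt
Reagents that add atoms: none
Why: Williamson etherification at the allylic bromide; the vinylic bromide does not react.

Step 10
Reactants: 14 C7 aldehyde; 17 2-bromoallyl PMB ether
Product: 19 C7 allylic alcohol (epimer mixture), via alkenylchromium dichloride 18 (not isolated)
Conditions: CrCl2, NiCl2 (2 mol%), DMF, rt
Reagents that add atoms: none
Why: Nozaki–Hiyama–Kishi coupling: nickel-catalysed formation of the alkenylchromium species, which adds only to the aldehyde and leaves the enone, silyl ethers and acetonide alone. The C7 configuration is irrelevant because it is erased in step 12.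

Step 11
Reactants: 19 C7 allylic alcohol
Product: 21 transposed primary allylic bromide (E/Z mixture), via allylic mesylate 20 (not isolated)
Conditions: MsCl, Et3N, CH2Cl2, −20 °C; then LiBr, THF, 0 °C to rt
Reagents that add atoms: lithium bromide, [Li+].[Br-]
Why: Mesylation followed by bromide displacement; the hindered, β-oxygenated secondary centre is attacked in the SN2′ sense at the free methylene terminus, and bromide exchange funnels the allylic isomers to the primary bromide.

Step 12
Reactants: 21 allylic bromide
Product: 23 cis-decalin carbinol C10 triethylsilyl ether, via allylindium dibromide 22 (not isolated)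
Conditions: In powder, DMF, rt, 0.01 M; aq NH4Cl
Reagents that add atoms: none
Why: Barbier allylation: zerovalent indium inserts into the C–Br bond and the allylindium adds through C7 (SE2′) to the C6 ketone in a closed Zimmerman–Traxler transition state. The all-cis substituents on C1, C10, C9 and C8 allow only the chair of ring B with C2 axial and the C10 silyl ether equatorial; the other chair would put three groups syn-axial. That chair forces cis ring fusion (axial C6–O, axial attack on the cyclohexenone) and puts C11 equatorial and cis to the new hydroxyl, which sets C6 and C7.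

Step 13
Reactants: 23 C10 triethylsilyl ether
Product: 24 cis-decalin 6,10-diol
Conditions: HF·pyridine, pyridine, THF, 0 °C
Reagents that add atoms: none
Why: Buffered fluoride removes the secondary triethylsilyl ether much faster than the primary TBDPS ether; acetonide and PMB ether are inert.

Step 14
Reactants: 24 cis-decalin 6,10-diol
Product: 25 cis-decalin C10 ketone
Conditions: Dess–Martin periodinane, NaHCO3, CH2Cl2, 0 °C to rt
Reagents that add atoms: none
Why: Only the secondary alcohol can be oxidised; buffered, non-basic conditions avoid retro-aldol of the β-hydroxy ketone and epimerisation at C1. The product is used crude.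

Step 15
Reactants: 25 cis-decalin C10 ketone
Product: 27 cis-decalin epoxy carbinol, via sulfonium betaine 26 (not isolated)
Conditions: Me3S+ I−, KN(SiMe3)2, THF, −10 °C; then 25, −10 to 0 °C
Reagents that add atoms: trimethylsulfonium iodide, C[S+](C)C.[I-]
Why: Corey–Chaykovsky epoxidation with dimethylsulfonium methylide under kinetic control. The lower face of the C10 carbonyl is screened by the axial C2 of ring A and the axial acetonide oxygen on C9, so the ylide adds from the top (axial) face; the epoxide oxygen ends equatorial and cis to C2. The ylide is too weak a base to form the tertiary alkoxide that would start a retro-aldol.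

Step 16
Reactants: 27 cis-decalin epoxy carbinol
Product: 29 ten-membered dienone, via potassium alkoxide 28 (not isolated)
Conditions: KOtBu (1.05 equiv), THF, −40 to 0 °C, short; AcOH in THF, −40 °C
Reagents that add atoms: none
Why: KOtBu deprotonates the tertiary C6 hydroxyl to alkoxide 28; the oxyanion pushes into the C1–C6 bond, which breaks as the C1=C10 π bond forms and the C10–O bond of the spiro-epoxide leaves, so the C6 ketone, the alkene and the C14 alkoxide arise together. The closest known reaction type is the Grob (Wharton) fragmentation of decalin-1,3-diol monosulfonates to cyclodecenones, together with epoxy alcohol fragmentations in which an epoxide C–O bond is the nucleofuge. No ring is closed by cyclisation: the ten-membered ring is released from the two fused six-membered rings by cleavage of their shared bond, so no closure mode applies and no cyclisation entropy is paid. No new stereocentre forms; C1, C6 and C10 become trigonal and C7, C8 and C9 are untouched. The geometry of C1=C10 is set by the ground-state chair of ring B (C11 equatorial): the epoxide oxygen is equatorial and antiperiplanar to C1–C6, and C2 is axial and antiperiplanar to C14, so C2 ends trans to C14 and cis to C9, the ring-cis Z alkene; C4=C5 stays ring-cis from the cyclohexene. The step must beat intramolecular opening of the epoxide by the alkoxide; oxetane formation would need attack at the quaternary C10, and tetrahydrofuran formation is a 5-endo attack at C14 with an O–C–O angle near 120° in this chair, whereas the fragmentation alignment is ideal. It must also beat enolisation at C7 next to the new ketone, which is why one equivalent of base, low temperature and a cold acidic quench are used.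

Step 17
Reactants: 29 ten-membered dienone
Product: 30 C14 TBDPS ether
Conditions: TBDPSCl, imidazole, DMF, 0 °C
Reagents that add atoms: tert-butyl(chloro)diphenylsilane, CC(C)(C)[Si](Cl)(c1ccccc1)c1ccccc1
Why: Silylation of the only free hydroxyl under non-enolising conditions; both primary allylic oxygens now carry the same acid-stable group.

Step 18
Reactants: 30 C14 TBDPS ether
Product: 31 (6R)-allylic alcohol
Conditions: NaBH4, CeCl3·7H2O, MeOH, −78 °C
Reagents that add atoms: none
Why: Luche 1,2-reduction of the enone. Hydride should enter from the outer face of the ring, anti to the C7–C11 bond held perpendicular to the carbonyl plane (Felkin–Anh), giving the 6R carbinol that leads to the trans lactone; the cold, weakly basic medium leaves C7 alone.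

Step 19
Reactants: 31 (6R)-allylic alcohol
Product: 32 6,12-diol
Conditions: DDQ, CH2Cl2/pH 7 buffer, 0 °C
Reagents that add atoms: none
Why: Oxidative cleavage of the PMB ether through its benzylic cation; silyl ethers and acetonide are inert, and the buffered, cold conditions keep the secondary allylic alcohol from being oxidised.

Step 20
Reactants: 32 6,12-diol
Product: 35 α-methylene lactone acetonide, via enal 33 (not isolated), via lactol 34 (not isolated)
Conditions: TEMPO (20 mol%), PhI(OAc)2 (2.5 equiv), CH2Cl2, rt
Reagents that add atoms: none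
Why: The oxoammonium oxidation takes the primary allylic alcohol much faster than the secondary one; the enal is trapped by the C6 hydroxyl as a five-membered lactol, which is oxidised on to the lactone (oxidative lactonisation). The trans ring fusion follows from the C6 and C7 configurations already set.

Step 21
Reactants: 35 α-methylene lactone acetonide
Product: 36 8,9-diol
Conditions: AcOH/H2O (4:1), 40 °C
Reagents that add atoms: none
Why: Mild acid hydrolysis of the dioxolane; primary TBDPS ethers and the lactone survive aqueous acetic acid.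

Step 22
Reactants: 36 8,9-diol
Product: 37 8-O-[(S)-2-methylbutanoyl] 9-ol
Conditions: (S)-2-methylbutanoic anhydride (1.2 equiv), DMAP (0.1 equiv), Et3N, CH2Cl2, −20 to 0 °C
Reagents that add atoms: (S)-2-methylbutanoic anhydride, CC[C@H](C)C(=O)OC(=O)[C@@H](C)CC
Why: DMAP-catalysed acylation with a branched anhydride at low temperature should select the more accessible C8 hydroxyl, because the C9 hydroxyl is flanked by the fully substituted C10 and its bulky silyloxymethyl group. The anhydride avoids ketene formation, so the acyl stereocentre is kept.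

Step 23
Reactants: 37 8-O-[(S)-2-methylbutanoyl] 9-ol
Product: 38 9-O-acetyl-8-O-[(S)-2-methylbutanoyl] bis(TBDPS) ether
Conditions: Ac2O, pyridine, DMAP (cat.), CH2Cl2, 0 °C to rt
Reagents that add atoms: acetic anhydride, CC(=O)OC(C)=O
Why: Fast acetylation of the remaining secondary allylic alcohol outruns migration of the hindered C8 ester.

Step 24
Reactants: 38 fully acylated bis(TBDPS) ether
Product: 39 target CNP0207247.12
Conditions: HF·pyridine, pyridine, THF, 0 °C to rt
Reagents that add atoms: none
Why: Buffered fluoride cleaves both primary allylic TBDPS ethers without the basicity that would trigger acyl migration, translactonisation or conjugate addition to the methylene lactone.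

## Compound list

1 | 3-ethoxycyclohex-2-en-1-one | CCOC1=CC(=O)CCC1 | starting material
2 | tributyl[(methoxymethoxy)methyl]stannane | CCCC[Sn](CCCC)(CCCC)COCOC | starting material
3 | 3-ethoxy-1-[(methoxymethoxy)methyl]cyclohex-2-en-1-ol (racemic, formed as its lithium alkoxide) | CCOC1=CC(O)(COCOC)CCC1 | intermediate
4 | 3-[(methoxymethoxy)methyl]cyclohex-2-en-1-one | O=C1C=C(COCOC)CCC1 | intermediate
5 | 3-(hydroxymethyl)cyclohex-2-en-1-one | O=C1C=C(CO)CCC1 | intermediate
6 | 3-{[tert-butyl(diphenyl)silyl]oxymethyl}cyclohex-2-en-1-one | O=C1C=C(CO[Si](c2ccccc2)(c3ccccc3)C(C)(C)C)CCC1 | intermediate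
7 | 2,3-O-isopropylidene-D-erythronolactone | O=C1OC[C@H]2OC(C)(C)O[C@@H]12 | starting material
8 | (4R,5R)-5-(hydroxymethyl)-N-methoxy-N,2,2-trimethyl-1,3-dioxolane-4-carboxamide | CON(C)C(=O)[C@@H]1OC(C)(C)O[C@@H]1CO | intermediate
9 | (4R,5R)-N-methoxy-N,2,2-trimethyl-5-[(triethylsilyl)oxymethyl]-1,3-dioxolane-4-carboxamide | CON(C)C(=O)[C@@H]1OC(C)(C)O[C@@H]1CO[Si](CC)(CC)CC | intermediate
10 | 2,3-O-isopropylidene-4-O-triethylsilyl-D-erythrose, (4R,5R)-2,2-dimethyl-5-[(triethylsilyl)oxymethyl]-1,3-dioxolane-4-carbaldehyde | O=C[C@@H]1OC(C)(C)O[C@@H]1CO[Si](CC)(CC)CC | intermediate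
11 | lithium cross-conjugated dienolate of 6 (OLi on C6, C1=C6 and C4=C5) | [Li]OC1=CCCC(CO[Si](c2ccccc2)(c3ccccc3)C(C)(C)C)=C1 | intermediate
12 | aldol adduct: enone 6 joined at C1 to C10 carbinol, 1,10-anti and 9,10-anti, C8/C9 acetonide, C7 OTES | O=C1C=C(CO[Si](c2ccccc2)(c3ccccc3)C(C)(C)C)CC[C@@H]1[C@H](O)[C@@H]4OC(C)(C)O[C@@H]4CO[Si](CC)(CC)CC | intermediate
13 | C10,C7 bis(triethylsilyl) ether of 12 | O=C1C=C(CO[Si](c2ccccc2)(c3ccccc3)C(C)(C)C)CC[C@@H]1[C@H](O[Si](CC)(CC)CC)[C@@H]4OC(C)(C)O[C@@H]4CO[Si](CC)(CC)CC | intermediate
14 | C7 aldehyde, C10 OTES | O=C1C=C(CO[Si](c2ccccc2)(c3ccccc3)C(C)(C)C)CC[C@@H]1[C@H](O[Si](CC)(CC)CC)[C@@H]4OC(C)(C)O[C@@H]4C=O | intermediate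
15 | 4-methoxybenzyl alcohol | COc1ccc(CO)cc1 | starting material
16 | 2,3-dibromoprop-1-ene | C=C(Br)CBr | starting material
17 | 1-{[(2-bromoprop-2-en-1-yl)oxy]methyl}-4-methoxybenzene | C=C(Br)COCc1ccc(OC)cc1 | intermediate
18 | [3-(4-methoxybenzyloxy)prop-1-en-2-yl]chromium dichloride | C=C([Cr](Cl)Cl)COCc1ccc(OC)cc1 | intermediate
19 | C7 allylic alcohol bearing the 3-(PMB-oxy)prop-1-en-2-yl unit (C7 epimers) | O=C1C=C(CO[Si](c2ccccc2)(c3ccccc3)C(C)(C)C)CC[C@@H]1[C@H](O[Si](CC)(CC)CC)[C@@H]4OC(C)(C)O[C@@H]4C(O)C(=C)COCc5ccc(OC)cc5 | intermediate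
20 | C7 methanesulfonate of 19 | O=C1C=C(CO[Si](c2ccccc2)(c3ccccc3)C(C)(C)C)CC[C@@H]1[C@H](O[Si](CC)(CC)CC)[C@@H]4OC(C)(C)O[C@@H]4C(OS(C)(=O)=O)C(=C)COCc5ccc(OC)cc5 | intermediate
21 | transposed allylic bromide, C7=C11 with C13 bromide and C12 OPMB (E/Z mixture) | O=C1C=C(CO[Si](c2ccccc2)(c3ccccc3)C(C)(C)C)CC[C@@H]1[C@H](O[Si](CC)(CC)CC)[C@@H]4OC(C)(C)O[C@@H]4C=C(CBr)COCc5ccc(OC)cc5 | intermediate
22 | allylindium dibromide from 21 (simplest formulation) | O=C1C=C(CO[Si](c2ccccc2)(c3ccccc3)C(C)(C)C)CC[C@@H]1[C@H](O[Si](CC)(CC)CC)[C@@H]4OC(C)(C)O[C@@H]4C=C(C[In](Br)Br)COCc5ccc(OC)cc5 | intermediate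
23 | cis-decalin carbinol: 6-OH, H1, C11 on the top face; C2, C5, O8, O9, O10 (TES) on the lower face; 4,5-ene, 15-OTBDPS, 12-OPMB | O[C@@]12C=C(CO[Si](c3ccccc3)(c4ccccc4)C(C)(C)C)CC[C@@H]1[C@H](O[Si](CC)(CC)CC)[C@@H]5OC(C)(C)O[C@@H]5[C@H]2C(=C)COCc6ccc(OC)cc6 | intermediate
24 | cis-decalin 6,10-diol | O[C@@]12C=C(CO[Si](c3ccccc3)(c4ccccc4)C(C)(C)C)CC[C@@H]1[C@H](O)[C@@H]5OC(C)(C)O[C@@H]5[C@H]2C(=C)COCc6ccc(OC)cc6 | intermediate
25 | cis-decalin 6-hydroxy-10-ketone | O[C@@]12C=C(CO[Si](c3ccccc3)(c4ccccc4)C(C)(C)C)CC[C@@H]1C(=O)[C@@H]5OC(C)(C)O[C@@H]5[C@H]2C(=C)COCc6ccc(OC)cc6 | intermediate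
26 | C10 oxido, C14 dimethylsulfonium betaine | O[C@@]12C=C(CO[Si](c3ccccc3)(c4ccccc4)C(C)(C)C)CC[C@@H]1[C@@]([O-])(C[S+](C)C)[C@@H]5OC(C)(C)O[C@@H]5[C@H]2C(=C)COCc6ccc(OC)cc6 | intermediate
27 | cis-decalin epoxy carbinol: C10 spiro-epoxide with oxygen on the lower face (cis to C2) and C14 on the top face; 6-OH, 8,9-acetonide, 15-OTBDPS, 12-OPMB | O[C@@]12C=C(CO[Si](c3ccccc3)(c4ccccc4)C(C)(C)C)CC[C@@H]1[C@@]5(CO5)[C@@H]6OC(C)(C)O[C@@H]6[C@H]2C(=C)COCc7ccc(OC)cc7 | intermediate
28 | potassium C6 alkoxide of 27 | [K]O[C@@]12C=C(CO[Si](c3ccccc3)(c4ccccc4)C(C)(C)C)CC[C@@H]1[C@@]5(CO5)[C@@H]6OC(C)(C)O[C@@H]6[C@H]2C(=C)COCc7ccc(OC)cc7 | intermediate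
29 | ten-membered 1(10)Z,4-dien-6-one with free 14-OH, 8,9-acetonide, 15-OTBDPS, 12-OPMB | O=C1/C=C(/CO[Si](c2ccccc2)(c3ccccc3)C(C)(C)C)CC/C=C(/CO)[C@@H]4OC(C)(C)O[C@@H]4[C@H]1C(=C)COCc5ccc(OC)cc5 | intermediate
30 | 14,15-bis(TBDPS) dienone | O=C1/C=C(/CO[Si](c2ccccc2)(c3ccccc3)C(C)(C)C)CC/C=C(/CO[Si](c6ccccc6)(c7ccccc7)C(C)(C)C)[C@@H]4OC(C)(C)O[C@@H]4[C@H]1C(=C)COCc5ccc(OC)cc5 | intermediate
31 | (6R,7S)-6-ol, 12-OPMB | O[C@@H]1/C=C(/CO[Si](c2ccccc2)(c3ccccc3)C(C)(C)C)CC/C=C(/CO[Si](c6ccccc6)(c7ccccc7)C(C)(C)C)[C@@H]4OC(C)(C)O[C@@H]4[C@H]1C(=C)COCc5ccc(OC)cc5 | intermediate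
32 | 6,12-diol | O[C@@H]1/C=C(/CO[Si](c2ccccc2)(c3ccccc3)C(C)(C)C)CC/C=C(/CO[Si](c6ccccc6)(c7ccccc7)C(C)(C)C)[C@@H]4OC(C)(C)O[C@@H]4[C@H]1C(=C)CO | intermediate
33 | 6-hydroxy-12-enal | O[C@@H]1/C=C(/CO[Si](c2ccccc2)(c3ccccc3)C(C)(C)C)CC/C=C(/CO[Si](c6ccccc6)(c7ccccc7)C(C)(C)C)[C@@H]4OC(C)(C)O[C@@H]4[C@H]1C(=C)C=O | intermediate
34 | 6,12-lactol (C12 epimers) | C=C1C(O)O[C@@H]2/C=C(/CO[Si](c3ccccc3)(c4ccccc4)C(C)(C)C)CC/C=C(/CO[Si](c5ccccc5)(c6ccccc6)C(C)(C)C)[C@@H]7OC(C)(C)O[C@@H]7[C@@H]12 | intermediate
35 | (6R,7S,8R,9S) trans-fused α-methylene lactone, 8,9-acetonide, 14,15-bis(TBDPS) | C=C1C(=O)O[C@@H]2/C=C(/CO[Si](c3ccccc3)(c4ccccc4)C(C)(C)C)CC/C=C(/CO[Si](c5ccccc5)(c6ccccc6)C(C)(C)C)[C@@H]7OC(C)(C)O[C@@H]7[C@@H]12 | intermediate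
36 | 8,9-diol lactone | C=C1C(=O)O[C@@H]2/C=C(/CO[Si](c3ccccc3)(c4ccccc4)C(C)(C)C)CC/C=C(/CO[Si](c5ccccc5)(c6ccccc6)C(C)(C)C)[C@H](O)[C@H](O)[C@@H]12 | intermediate
37 | 8-O-[(S)-2-methylbutanoyl] 9-ol | C=C1C(=O)O[C@@H]2/C=C(/CO[Si](c3ccccc3)(c4ccccc4)C(C)(C)C)CC/C=C(/CO[Si](c5ccccc5)(c6ccccc6)C(C)(C)C)[C@H](O)[C@H](OC(=O)[C@@H](C)CC)[C@@H]12 | intermediate
38 | 9-O-acetyl-8-O-[(S)-2-methylbutanoyl] 14,15-bis(TBDPS) ether | C=C1C(=O)O[C@@H]2/C=C(/CO[Si](c3ccccc3)(c4ccccc4)C(C)(C)C)CC/C=C(/CO[Si](c5ccccc5)(c6ccccc6)C(C)(C)C)[C@H](OC(C)=O)[C@H](OC(=O)[C@@H](C)CC)[C@@H]12 | intermediate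
39 | CNP0207247.12, (6R,7S,8R,9S) | C=C1C(=O)O[C@@H]2/C=C(/CO)CC/C=C(/CO)[C@H](OC(C)=O)[C@H](OC(=O)[C@@H](C)CC)[C@@H]12 | target

## Step count and least certain steps

Total step count: 24. Longest linear sequence: 21 steps (from 7 through steps 3 to 8 and 10 to 24).

**Step 16 (key step).** The likeliest failures are enolisation at C7 by the product alkoxide (epimerisation, or migration of the C11=C13 alkene into conjugation) and slow fragmentation that lets the alkoxide open the epoxide instead. Fallback, from 25 back to 29: treat β-hydroxy ketone 25 with KN(SiMe3)2 and N-phenylbis(trifluoromethanesulfonimide) at low temperature. The alkoxide undergoes retro-aldol cleavage of the same C1–C6 bond, and the C10 enolate released (C2 trans to the oxygen, as the chair dictates) is trapped as the ten-membered enol triflate F1. Stille hydroxymethylation of F1 with (tributylstannyl)methanol, Pd(PPh3)4 (zerovalent palladium) and LiCl then installs C14 and gives 29.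

**Step 12 (Barbier ring closure).** Poor facial control at C6/C7, protodehalogenation, or intermolecular coupling could lower the yield of the single cis-fused isomer. Fallback, from 14 back to 23: Baylis–Hillman reaction of aldehyde 14 with ethyl acrylate (DABCO) gives hydroxy ester F2. NBS/Me2S converts it to the (Z)-2-(bromomethyl)enoate F3. Zinc-mediated intramolecular Reformatsky-type allylation, which has strong precedent for cis products, closes ring B as the cis-fused α-methylene lactone F4. iBu2AlH reduces F4 to diol F5, and NaH/4-methoxybenzyl chloride etherifies the primary hydroxyl to give 23.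

**Step 15 (epoxidation).** Retro-aldol or C1 epimerisation of the β-hydroxy ketone under the basic ylide, β-elimination of the acetonide oxygen, or attack from the lower face would all damage the precursor. Fallback, from 25 back to 27: add chloromethyllithium (from ICH2Cl and MeLi, THF, −78 °C), which reacts far below the temperature at which enolisation or retro-aldol matter, to give chlorohydrin F6. Closing F6 with K2CO3 in methanol gives 27.

**Step 18 (C6 reduction).** Facial selectivity on the flexible ten-membered enone cannot be predicted with confidence; attack anti to the ring bond C7–C8 instead of anti to C11 would give the 6-epimer and hence the cis lactone. Fallback, from 30 back to 31: the same reduction gives the 6S alcohol F7. Mitsunobu inversion with 4-nitrobenzoic acid, PPh3 and DIAD gives the 6R ester F8, and methanolysis (K2CO3, MeOH) gives 31.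

**Step 22 (selective C8 acylation).** Acylation at O9, double acylation, acyl migration between the vicinal oxygens, or lactone migration to O8 once that hydroxyl is free could all occur. Fallback, from 36 back to 38: if O9 proves the more reactive oxygen, reverse the order. Acetylate first with acetyl chloride and 2,4,6-collidine at −78 °C to the 9-acetate 8-ol F9, then esterify the C8 hydroxyl with (S)-2-methylbutanoic anhydride and DMAP to reach 38. The unwanted monoester can be recycled by base-induced acyl migration.

## Further compounds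

F1 | step 16 | ten-membered 6-oxo C10 enol triflate (C1=C10, C2 trans to OTf) | O=C1/C=C(/CO[Si](c2ccccc2)(c3ccccc3)C(C)(C)C)CC/C=C(/OS(=O)(=O)C(F)(F)F)[C@@H]4OC(C)(C)O[C@@H]4[C@H]1C(=C)COCc5ccc(OC)cc5
F2 | step 12 | Baylis–Hillman adduct of 14 with ethyl acrylate (C7 epimers) | O=C1C=C(CO[Si](c2ccccc2)(c3ccccc3)C(C)(C)C)CC[C@@H]1[C@H](O[Si](CC)(CC)CC)[C@@H]4OC(C)(C)O[C@@H]4C(O)C(=C)C(=O)OCC
F3 | step 12 | (Z)-2-(bromomethyl)enoate | O=C1C=C(CO[Si](c2ccccc2)(c3ccccc3)C(C)(C)C)CC[C@@H]1[C@H](O[Si](CC)(CC)CC)[C@@H]4OC(C)(C)O[C@@H]4/C=C(\CBr)C(=O)OCC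
F4 | step 12 | cis-fused α-methylene lactone on the cis-decalin (O6 acylated by C12), C10 OTES | C=C1C(=O)O[C@@]23C=C(CO[Si](c5ccccc5)(c6ccccc6)C(C)(C)C)CC[C@@H]2[C@H](O[Si](CC)(CC)CC)[C@@H]4OC(C)(C)O[C@@H]4[C@@H]13
F5 | step 12 | cis-decalin 6,12-diol, C10 OTES | O[C@@]12C=C(CO[Si](c3ccccc3)(c4ccccc4)C(C)(C)C)CC[C@@H]1[C@H](O[Si](CC)(CC)CC)[C@@H]5OC(C)(C)O[C@@H]5[C@H]2C(=C)CO
F6 | step 15 | C10 chlorohydrin (C10 OH on the lower face, C14 chloride on the top face) | O[C@@]12C=C(CO[Si](c3ccccc3)(c4ccccc4)C(C)(C)C)CC[C@@H]1[C@@](O)(CCl)[C@@H]5OC(C)(C)O[C@@H]5[C@H]2C(=C)COCc6ccc(OC)cc6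
F7 | step 18 | 6S epimer of 31 | O[C@H]1/C=C(/CO[Si](c2ccccc2)(c3ccccc3)C(C)(C)C)CC/C=C(/CO[Si](c6ccccc6)(c7ccccc7)C(C)(C)C)[C@@H]4OC(C)(C)O[C@@H]4[C@H]1C(=C)COCc5ccc(OC)cc5
F8 | step 18 | 4-nitrobenzoate of 31 | O=C(O[C@@H]1/C=C(/CO[Si](c2ccccc2)(c3ccccc3)C(C)(C)C)CC/C=C(/CO[Si](c6ccccc6)(c7ccccc7)C(C)(C)C)[C@@H]4OC(C)(C)O[C@@H]4[C@H]1C(=C)COCc5ccc(OC)cc5)c8ccc(cc8)[N+](=O)[O-]
F9 | step 22 | 9-O-acetyl 8-ol | C=C1C(=O)O[C@@H]2/C=C(/CO[Si](c3ccccc3)(c4ccccc4)C(C)(C)C)CC/C=C(/CO[Si](c5ccccc5)(c6ccccc6)C(C)(C)C)[C@H](OC(C)=O)[C@H](O)[C@@H]12
A1 | alternative 1 | 9-hydroxy macrocycle, 14,15-bis(TBS) ether, 8-O-(S)-2-methylbutanoate | C=C1C(=O)O[C@@H]2/C=C(/CO[Si](C)(C)C(C)(C)C)CC/C=C(/CO[Si](C)(C)C(C)(C)C)[C@H](O)[C@H](OC(=O)[C@@H](C)CC)[C@@H]12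
A2 | alternative 1 | seco C9 aldehyde with C10 alkenyl iodide | C=C1C(=O)O[C@H](/C=C(/CO[Si](C)(C)C(C)(C)C)CC/C=C(/CO[Si](C)(C)C(C)(C)C)I)[C@H]1[C@@H](OC(=O)[C@@H](C)CC)C=O
A3 | alternative 2 | protected ten-membered trans lactone without C13 | C1C(=O)O[C@@H]2/C=C(/CO[Si](c3ccccc3)(c4ccccc4)C(C)(C)C)CC/C=C(/CO[Si](c5ccccc5)(c6ccccc6)C(C)(C)C)[C@@H]7OC(C)(C)O[C@@H]7[C@@H]12
A4 | alternative 2 | γ-methoxy lactone with tethered (E)-vinylsilane | COC1OC(=O)C[C@@H]1[C@H]2OC(C)(C)O[C@H]2/C(CO[Si](c3ccccc3)(c4ccccc4)C(C)(C)C)=C\CC/C(CO[Si](c5ccccc5)(c6ccccc6)C(C)(C)C)=C\[Si](C)(C)C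
A5 | alternative 3 | ten-membered 8-hydroxy-9-ketone with the C11 methylene unit | O=C1[C@H](O)[C@@H](C(=C)COCc2ccc(OC)cc2)[C@H](O[Si](C)(C)C(C)(C)C)/C=C(/CO[Si](C)(C)C(C)(C)C)CC/C=C1/CO[Si](C)(C)C(C)(C)C
A6 | alternative 3 | thirteen-membered C9 keto ether | O=C1COC/C(COCc2ccc(OC)cc2)=C/[C@H](O[Si](C)(C)C(C)(C)C)/C=C(/CO[Si](C)(C)C(C)(C)C)CC/C=C1/CO[Si](C)(C)C(C)(C)C
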